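**Plan**
- Retrosynthesis: the side-chain ester C–O bond is cut first, then the C1–C2 bond of quinone ring B (which reverts to a four-membered ring bearing an alkynyl carbinol), then the C3–C4 bond (acetylide plus dione carbonyl), and last the two bonds fusing the four-membered ring to ring A (aryne plus ketene acetal).
- Enabling feature: ring B (C1, C2, C3, C4, C4a, C8a) is a 1,4-quinone with the side chain on C2, hydrogen on C3, C1=O peri to the C8 hydroxyl and C4=O peri to the C5 methoxyl. This is the pattern an aryl-fused enynyl ketene delivers on closure, and the C5 and C8 oxygens can be differentiated beforehand on the symmetric dimethoxy dione.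
- Forward: ring A is bought; the four-membered ring is fused on by aryne [2+2] cycloaddition, oxidised to the 1,2-dione and mono-demethylated. The alkyne side chain is made separately, the halves are joined by acetylide addition, thermolysis closes ring B, and desilylation and acylation finish the route.
- Stereochemistry: the only stereocentre, (S) at the side-chain carbinol, is set by Noyori asymmetric transfer hydrogenation of an ynone with the (S,S)-configured ruthenium catalyst and is carried through untouched.

Key step: step 11

Assumption: adduct 20 is used as the mixture of epimers at the ring carbinol carbon, since that carbon becomes the C4 carbonyl.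

**Step 1**
Reactants: 1 2-bromo-1,4-dimethoxybenzene; 2 1,1-dimethoxyethene
Product: 5 3,6-dimethoxybenzocyclobutenone, via 3,6-dimethoxybenzyne 3 (not isolated), via benzocyclobutenone dimethyl ketal 4 (not isolated)
Conditions: NaNH2, 2 (excess), THF, reflux; then 1 M HCl, THF–H2O, rt
Reagents that add atoms: water, O
Why: Sodium amide removes the ring hydrogen flanked by bromine and methoxyl and expels bromide to give the symmetric aryne 3, which the electron-rich ketene acetal captures in a stepwise [2+2] cycloaddition (aryne–ketene acetal cycloaddition) to give ketal 4 as one regioisomer, and dilute acid then hydrolyses the ketal to the strained ketone without touching the aryl ethers.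

**Step 2**
Reactants: 5 3,6-dimethoxybenzocyclobutenone
Product: 6 2,2-dibromo-3,6-dimethoxybenzocyclobutenone
Conditions: NBS (2.2 equiv), (PhCO2)2 (cat.), CCl4, reflux
Reagents that add atoms: N-bromosuccinimide, O=C1CCC(=O)N1Br
Why: Wohl–Ziegler radical bromination takes both hydrogens of the only benzylic CH2, which is also alpha to the carbonyl, while the non-polar medium disfavours ionic bromination of the electron-rich ring.

**Step 3**
Reactants: 6 2,2-dibromo-3,6-dimethoxybenzocyclobutenone
Product: 7 3,6-dimethoxybenzocyclobutene-1,2-dione
Conditions: 50% aq. H2SO4, 60 °C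
Reagents that add atoms: water, O
Why: Acid hydrolysis of a geminal dibromide to a carbonyl group converts the CBr2 carbon into the second ketone, and the benzocyclobutenedione and both aryl methyl ethers are stable to aqueous sulfuric acid at this temperature.

**Step 4**
Reactants: 7 3,6-dimethoxybenzocyclobutene-1,2-dione
Product: 8 3-hydroxy-6-methoxybenzocyclobutene-1,2-dione
Conditions: BCl3 (1.1 equiv), CH2Cl2, −78 to 0 °C; H2O work-up
Reagents that add atoms: none
Why: Lewis-acid cleavage of an aryl methyl ether that is conjugated to a carbonyl group (a vinylogous ester) by BCl3: the two methoxyls of 7 are equivalent so either cleavage gives 8, and the aryloxyboron species formed first is a poorer donor toward a second BCl3, which together with the limited charge of reagent should stop the reaction at the mono-phenol.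

**Step 5**
Reactants: 9 4-methylpent-3-enoic acid
Product: 11 N-methoxy-N,4-dimethylpent-3-enamide, via acyl imidazole 10 (not isolated)
Conditions: 1,1'-carbonyldiimidazole, CH2Cl2, rt; then MeNH(OMe)·HCl, rt
Reagents that add atoms: N,O-dimethylhydroxylamine hydrochloride, CNOC.Cl
Why: Amide formation through the acyl imidazole 10, which forms with loss of carbon dioxide and is then opened by the hydroxylamine under conditions mild enough to leave the beta,gamma-alkene out of conjugation.

**Step 6**
Reactants: 11 N-methoxy-N,4-dimethylpent-3-enamide; 12 ethynyltrimethylsilane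
Product: 14 6-methyl-1-(trimethylsilyl)hept-5-en-1-yn-3-one, via lithium (trimethylsilyl)acetylide 13 (not isolated)
Conditions: 12, n-BuLi, THF, −78 °C; add 11, −78 to 0 °C; pour into cold 1 M HCl
Reagents that add atoms: none
Why: Weinreb ketone synthesis: lithium acetylide 13 adds once to the amide to give a chelated tetrahedral adduct that cannot collapse until the acidic quench, which at the same time protonates the released hydroxylamine and keeps it from adding to the ynone.

**Step 7**
Reactants: 14 6-methyl-1-(trimethylsilyl)hept-5-en-1-yn-3-one
Product: 15 (S)-6-methyl-1-(trimethylsilyl)hept-5-en-1-yn-3-ol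
Conditions: Ru[(S,S)-TsNCHPhCHPhNH](η6-p-cymene) (1 mol%), i-PrOH, rt
Reagents that add atoms: none
Why: Noyori asymmetric transfer hydrogenation of an alkynyl ketone under base-free conditions: the (S,S)-diamine complex delivers hydride to the carbonyl face that gives the (S)-propargylic alcohol, the alkynyl group taking the place an aryl group occupies in aryl ketone reductions, and neither the alkyne nor the trisubstituted alkene is reduced.

**Step 8**
Reactants: 15 (S)-6-methyl-1-(trimethylsilyl)hept-5-en-1-yn-3-ol
Product: 16 (S)-3-(tert-butyldimethylsilyloxy)-6-methyl-1-(trimethylsilyl)hept-5-en-1-yne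
Conditions: TBSCl, imidazole, DMF, rt
Reagents that add atoms: tert-butyldimethylsilyl chloride, CC(C)(C)[Si](C)(C)Cl
Why: Standard imidazole-promoted silylation of a secondary alcohol gives the tert-butyldimethylsilyl ether that must mask the hydroxyl during acetylide formation and thermolysis.

**Step 9**
Reactants: 16 (S)-3-(tert-butyldimethylsilyloxy)-6-methyl-1-(trimethylsilyl)hept-5-en-1-yne
Product: 17 (S)-3-(tert-butyldimethylsilyloxy)-6-methylhept-5-en-1-yne
Conditions: K2CO3 (0.2 equiv), MeOH, rt
Reagents that add atoms: none
Why: Methoxide-mediated protodesilylation cleaves only the carbon-bound trimethylsilyl group of the alkyne, the oxygen-bound tert-butyldimethylsilyl group and the non-acidic propargylic stereocentre being unaffected.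

**Step 10**
Reactants: 8 3-hydroxy-6-methoxybenzocyclobutene-1,2-dione; 17 (S)-3-(tert-butyldimethylsilyloxy)-6-methylhept-5-en-1-yne
Product: 20 2-[(S)-3-(tert-butyldimethylsilyloxy)-6-methylhept-5-en-1-yn-1-yl]-2,6-dihydroxy-3-methoxybenzocyclobutenone (mixture of C2 epimers), via lithium phenoxide 18 (not isolated), via lithium acetylide 19 (not isolated)
Conditions: 8, LiN(SiMe3)2 (1.05 equiv), THF, −78 °C; 17, n-BuLi (1.0 equiv), THF, −78 °C; acetylide added to phenoxide, −78 °C; aq. NH4Cl at −78 °C
Reagents that add atoms: none
Why: 1,2-Addition of a lithium acetylide to a benzocyclobutenedione carbonyl: prior deprotonation turns the carbonyl ortho to the phenoxide into a vinylogous carboxylate, so acetylide 19 should attack the other carbonyl, the one next to the methoxyl-bearing carbon, and a cold quench protects the adduct from anion-driven ring opening.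

**Step 11**
Reactants: 20 2-[(S)-3-(tert-butyldimethylsilyloxy)-6-methylhept-5-en-1-yn-1-yl]-2,6-dihydroxy-3-methoxybenzocyclobutenone
Product: 23 2-[(S)-1-(tert-butyldimethylsilyloxy)-4-methylpent-3-en-1-yl]-8-hydroxy-5-methoxy-1,4-naphthoquinone, via enynyl ketene 21 (not isolated), via ring B diradical 22 (not isolated)
Conditions: p-xylene (0.01 M, degassed), reflux (138 °C)
Reagents that add atoms: none
Why: Moore rearrangement: heating opens the four-membered ring of 20 by conrotatory four-electron electrocyclic cleavage of the C(=O)–C(OH) bond, the hydroxyl rotating outward and the alkynyl group inward, to give the ortho-quinoid enynyl ketene 21. The ketene carbon (future C1) then bonds to the distal alkyne carbon (future C2) in a 6-endo-dig closure that forms ring B and restores the aromaticity of ring A, giving diradical 22 with oxygen-centred spin at the C1 oxygen and a sigma radical at C3. Transfer of the hydroxyl hydrogen from the C4 oxygen to C3 collapses 22 to quinone 23; the closest known reaction is the thermolysis of 4-alkynyl-4-hydroxycyclobutenones and of their benzo-fused analogues to benzoquinones and naphthoquinones. No stereocentre is created: the carbinol carbon of 20 becomes the C4 carbonyl, so both epimers converge, and the (S) centre lies outside the reacting array and is neither enolisable nor ionisable under neutral thermolysis. The step needs six-membered over five-membered closure, which the sp3, non-radical-stabilising substituent on the alkyne secures, and it needs the side chain to end on C2 beside the carbonyl peri to the C8 hydroxyl, which is fixed by the carbinol of 20 lying on the methoxyl side. High dilution keeps the free phenol, which cannot reach the ketene within the same molecule, from capturing it between molecules.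

**Step 12**
Reactants: 23 2-[(S)-1-(tert-butyldimethylsilyloxy)-4-methylpent-3-en-1-yl]-8-hydroxy-5-methoxy-1,4-naphthoquinone
Product: 24 8-hydroxy-2-[(S)-1-hydroxy-4-methylpent-3-en-1-yl]-5-methoxy-1,4-naphthoquinone
Conditions: HF·pyridine, pyridine, THF, 0 °C to rt
Reagents that add atoms: none
Why: Fluoride cleavage of the secondary silyl ether with buffered HF·pyridine, chosen because it is non-basic and so leaves the base-sensitive hydroxyquinone, both alkenes and the stereocentre alone.

**Step 13**
Reactants: 24 8-hydroxy-2-[(S)-1-hydroxy-4-methylpent-3-en-1-yl]-5-methoxy-1,4-naphthoquinone; 25 3-methylbut-2-enoic acid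
Product: 26 (S)-1-(8-hydroxy-5-methoxy-1,4-dioxo-1,4-dihydronaphthalen-2-yl)-4-methylpent-3-en-1-yl 3-methylbut-2-enoate
Conditions: DCC, DMAP (0.1 equiv), CH2Cl2, 0 °C
Reagents that add atoms: none
Why: Steglich esterification (carbodiimide activation with nucleophilic catalysis) acylates the secondary alcohol with retention at the stereocentre because the C–O bond of the carbinol is not broken, while the C8 phenol, hydrogen-bonded to the C1 carbonyl, is too poor a nucleophile to compete.

**Compound list**
1 | 2-bromo-1,4-dimethoxybenzene | COc1ccc(OC)c(Br)c1 | starting material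
2 | 1,1-dimethoxyethene | C=C(OC)OC | starting material
3 | 3,6-dimethoxybenzyne (1,4-dimethoxy-2,3-didehydrobenzene) | COC1=CC=C(OC)C#C1 | intermediate (not isolated)
4 | 1,1,3,6-tetramethoxy-1,2-dihydrobenzocyclobutene (dimethyl ketal of 5) | COc1ccc(OC)c2c1CC2(OC)OC | intermediate (not isolated)
5 | 3,6-dimethoxybenzocyclobutenone | COc1ccc(OC)c2c1CC2=O | intermediate
6 | 2,2-dibromo-3,6-dimethoxybenzocyclobutenone | COc1ccc(OC)c2c1C(Br)(Br)C2=O | intermediate
7 | 3,6-dimethoxybenzocyclobutene-1,2-dione | COc1ccc(OC)c2c1C(=O)C2=O | intermediate
8 | 3-hydroxy-6-methoxybenzocyclobutene-1,2-dione | COc1ccc(O)c2c1C(=O)C2=O | intermediate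
9 | 4-methylpent-3-enoic acid | CC(C)=CCC(=O)O | starting material
10 | 1-(4-methylpent-3-enoyl)imidazole | CC(C)=CCC(=O)n1ccnc1 | intermediate (not isolated)
11 | N-methoxy-N,4-dimethylpent-3-enamide | CC(C)=CCC(=O)N(C)OC | intermediate
12 | ethynyltrimethylsilane | C#C[Si](C)(C)C | starting material
13 | lithium (trimethylsilyl)acetylide | [Li]C#C[Si](C)(C)C | intermediate (not isolated)
14 | 6-methyl-1-(trimethylsilyl)hept-5-en-1-yn-3-one | CC(C)=CCC(=O)C#C[Si](C)(C)C | intermediate
15 | (S)-6-methyl-1-(trimethylsilyl)hept-5-en-1-yn-3-ol | C[Si](C)(C)C#C[C@H](CC=C(C)C)O | intermediate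
16 | (S)-3-(tert-butyldimethylsilyloxy)-6-methyl-1-(trimethylsilyl)hept-5-en-1-yne | C[Si](C)(C)C#C[C@H](CC=C(C)C)O[Si](C)(C)C(C)(C)C | intermediate
17 | (S)-3-(tert-butyldimethylsilyloxy)-6-methylhept-5-en-1-yne | C#C[C@H](CC=C(C)C)O[Si](C)(C)C(C)(C)C | intermediate
18 | lithium phenoxide of 8 (lithium 6-methoxy-1,2-dioxobenzocyclobuten-3-olate) | COc1ccc(O[Li])c2c1C(=O)C2=O | intermediate (not isolated)
19 | lithium acetylide of 17 | [Li]C#C[C@H](CC=C(C)C)O[Si](C)(C)C(C)(C)C | intermediate (not isolated)
20 | 2-[(S)-3-(tert-butyldimethylsilyloxy)-6-methylhept-5-en-1-yn-1-yl]-2,6-dihydroxy-3-methoxybenzocyclobutenone (both C2 epimers) | COc1ccc(O)c2c1C(O)(C#C[C@H](CC=C(C)C)O[Si](C)(C)C(C)(C)C)C2=O | intermediate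
21 | ortho-quinoid enynyl ketene from ring opening of 20 (ketene on the ring carbon next to C–OH, hydroxy-enyne on the ring carbon next to C–OMe) | COC1=CC=C(O)C(=C=O)C1=C(O)C#C[C@H](CC=C(C)C)O[Si](C)(C)C(C)(C)C | intermediate (not isolated)
22 | ring B diradical (naphthalene with oxyl radical on the C1 oxygen, sigma radical at C3, hydroxyl at C4) | COc1ccc(O)c2c([O])c([C@H](CC=C(C)C)O[Si](C)(C)C(C)(C)C)[c]c(O)c12 | intermediate (not isolated)
23 | 2-[(S)-1-(tert-butyldimethylsilyloxy)-4-methylpent-3-en-1-yl]-8-hydroxy-5-methoxy-1,4-naphthoquinone | COc1ccc(O)c2c1C(=O)C=C([C@H](CC=C(C)C)O[Si](C)(C)C(C)(C)C)C2=O | intermediate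
24 | 8-hydroxy-2-[(S)-1-hydroxy-4-methylpent-3-en-1-yl]-5-methoxy-1,4-naphthoquinone | COc1ccc(O)c2c1C(=O)C=C([C@H](CC=C(C)C)O)C2=O | intermediate
25 | 3-methylbut-2-enoic acid | CC(C)=CC(=O)O | starting material
26 | (S)-1-(8-hydroxy-5-methoxy-1,4-dioxo-1,4-dihydronaphthalen-2-yl)-4-methylpent-3-en-1-yl 3-methylbut-2-enoate | COc1ccc(O)c2c1C(=O)C=C([C@H](CC=C(C)C)OC(=O)C=C(C)C)C2=O | target

**Step count**
Total: 13 steps. Longest linear sequence: 9 steps (steps 5 to 13, from 4-methylpent-3-enoic acid). The ring A branch (steps 1 to 4) joins at step 10.

**Steps most likely to fail**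

Step 10 (acetylide addition to the phenoxide of the dione). The site control may be lost, with the acetylide also attacking the carbonyl beside the phenoxide, or the doubly charged adduct may open its four-membered ring before the quench. The fallback sets out from symmetric dione 7 and alkyne 17 (as its lithium acetylide 19), where no site question exists. Addition in THF at −78 °C should give 2-[(S)-3-(tert-butyldimethylsilyloxy)-6-methylhept-5-en-1-yn-1-yl]-2-hydroxy-3,6-dimethoxybenzocyclobutenone F1. In this compound the two methoxyls are no longer equivalent, because only the C6 methoxyl is conjugated with the remaining ketone. BCl3 in CH2Cl2 at −78 °C with short contact should therefore cleave that ether alone, and the route is rejoined at 20.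

Step 11 (thermal ring expansion). The ketene–alkyne closure may partition toward the five-membered alkylidene-indandione manifold, or the ketene may be captured by the phenol of a second molecule. The fallback replaces the alkyne by an alkene so that ring B closes by a pericyclic path with no diradical and no choice of ring size. It sets out from alkyne 17 and phenol 8 (as lithium phenoxide 18).
- Hydrozirconation of 17 with Cp2Zr(H)Cl in THF followed by iodine should give (S,E)-3-(tert-butyldimethylsilyloxy)-1-iodo-6-methylhepta-1,5-diene F2.
- Exchange with t-BuLi (2 equiv, Et2O, −78 °C) should give the (S,E)-alkenyllithium F3.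
- Addition of this reagent to 18 under the site control of step 10 should give 2-[(S,E)-3-(tert-butyldimethylsilyloxy)-6-methylhepta-1,5-dien-1-yl]-2,6-dihydroxy-3-methoxybenzocyclobutenone F4.
- Heating in toluene at 110 °C should open the ring, close the resulting triene by six-electron electrocyclisation and, after enolisation, give 2-[(S)-1-(tert-butyldimethylsilyloxy)-4-methylpent-3-en-1-yl]-5-methoxynaphthalene-1,4,8-triol F5.
- Oxidation of the hydroquinone with Ag2O or air returns the route at 23.

Step 4 (mono-demethylation). The cleavage may stall or run on to the diol, because the peri oxygens across a four-membered ring lie too far apart for the boron chelate that usually makes such cleavages selective. The fallback sets out from 7. Excess BBr3 (CH2Cl2, −78 °C to rt) removes both methyl groups to give 3,6-dihydroxybenzocyclobutene-1,2-dione F6. One equivalent of base (K2CO3, DMF) then forms the mono-phenoxide, whose remaining hydroxyl is much less acidic, and MeI (1 equiv) methylates it to rejoin the route at 8. Doubly methylated material is 7 itself and is recycled.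

**Further compounds**
F1 | step 10 | 2-[(S)-3-(tert-butyldimethylsilyloxy)-6-methylhept-5-en-1-yn-1-yl]-2-hydroxy-3,6-dimethoxybenzocyclobutenone | COc1ccc(OC)c2c1C(O)(C#C[C@H](CC=C(C)C)O[Si](C)(C)C(C)(C)C)C2=O
F2 | step 11 | (S,E)-3-(tert-butyldimethylsilyloxy)-1-iodo-6-methylhepta-1,5-diene | I/C=C/[C@H](CC=C(C)C)O[Si](C)(C)C(C)(C)C
F3 | step 11 | (S,E)-[3-(tert-butyldimethylsilyloxy)-6-methylhepta-1,5-dien-1-yl]lithium | [Li]/C=C/[C@H](CC=C(C)C)O[Si](C)(C)C(C)(C)C
F4 | step 11 | 2-[(S,E)-3-(tert-butyldimethylsilyloxy)-6-methylhepta-1,5-dien-1-yl]-2,6-dihydroxy-3-methoxybenzocyclobutenone | COc1ccc(O)c2c1C(O)(/C=C/[C@H](CC=C(C)C)O[Si](C)(C)C(C)(C)C)C2=O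
F5 | step 11 | 2-[(S)-1-(tert-butyldimethylsilyloxy)-4-methylpent-3-en-1-yl]-5-methoxynaphthalene-1,4,8-triol | COc1ccc(O)c2c(O)c([C@H](CC=C(C)C)O[Si](C)(C)C(C)(C)C)cc(O)c12
F6 | step 4 | 3,6-dihydroxybenzocyclobutene-1,2-dione | Oc1ccc(O)c2c1C(=O)C2=O
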